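**Retrosynthetic overview**
1. The last cut removes two O-alkyl groups with BCl3. These are the 5-O-methyl ether of unit 2 (the 5,7-dihydroxy-4'-methoxyflavone) and the 4'-O-benzyl ether of unit 1 (the 5-hydroxy-7-methoxyflavone).
2. Ring C of unit 2 is opened at C4–C4a and O1–C2. This gives ethyl 4-methoxybenzoylacetate and a 2-aryl-5-methoxyresorcinol, joined in the forward sense by an acid-free thermal ketoester annulation.
3. Structural feature: C8 of unit 2, the carbon bonded to C3' of ring B of unit 1, is C2 of that resorcinol and lies on its local two-fold axis (C2···C5). The two open CH carbons are therefore interchangeable, and each is flanked by one OH and the capped OMe, so annulation on either side gives the same 8-aryl flavone.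
4. The C3'–C8 biaryl bond comes from a Suzuki coupling of a 3'-iodoflavone with the boronate of ortho-lithiated 5-methoxyresorcinol bis(MOM) ether. Ring C of unit 1 comes from a chalcone by I2/DMSO cyclisation.
5. Ring order: all four benzene rings are bought, ring C of unit 1 is closed first (step 4), and ring C of unit 2 is closed last (step 9).

Key step: step 9

Assumption: the target SMILES has no stereocentre and no descriptor for the C3'–C8 axis, so the axis is treated as configurationally undefined; the two mirror-related annulation sites of the key step would give both axial senses equally.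

**Step 1**
Reactants: 1 4-hydroxy-3-iodobenzaldehyde
Product: 2 4-(benzyloxy)-3-iodobenzaldehyde
Conditions: BnBr (1.1 equiv), K2CO3, DMF, rt
Reagents that add atoms: benzyl bromide, BrCc1ccccc1
Why: Williamson etherification (SN2 of the phenoxide on benzyl bromide), in which the aldehyde and the aryl iodide are inert to K2CO3.

**Step 2**
Reactants: 3 2',6'-dihydroxy-4'-methoxyacetophenone
Product: 4 2'-hydroxy-4'-methoxy-6'-(methoxymethoxy)acetophenone
Conditions: MOMCl (1.1 equiv), K2CO3, acetone, 0 °C to rt
Reagents that add atoms: chloromethyl methyl ether (MOMCl), COCCl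
Why: Williamson-type O-alkylation of one of two equivalent hydroxyls, after which the remaining one is locked in a hydrogen bond to the acetyl carbonyl and is not alkylated by a weak base and one equivalent of reagent.

**Step 3**
Reactants: 2 4-(benzyloxy)-3-iodobenzaldehyde; 4 2'-hydroxy-4'-methoxy-6'-(methoxymethoxy)acetophenone
Product: 5 (E)-4-benzyloxy-2'-hydroxy-3-iodo-4'-methoxy-6'-(methoxymethoxy)chalcone
Conditions: KOH (excess), EtOH/H2O, rt; cold dilute HCl to pH 5–6
Reagents that add atoms: none
Why: Claisen–Schmidt condensation of the methyl ketone enolate with a non-enolisable aldehyde followed by E1cB dehydration to the conjugated E-enone, helped by the fact that only one phenoxide charge sits on the ketone partner.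

**Step 4**
Reactants: 5 (E)-4-benzyloxy-2'-hydroxy-3-iodo-4'-methoxy-6'-(methoxymethoxy)chalcone
Product: 7 4'-benzyloxy-5-hydroxy-3'-iodo-7-methoxyflavone, via 5-O-MOM flavone 6 (not isolated)
Conditions: I2 (0.1 equiv), DMSO, 130 °C; aq. Na2S2O3; crude in 3 M HCl, MeOH/THF, 60 °C
Reagents that add atoms: none
Why: Iodine/DMSO oxidative cyclisation of a 2'-hydroxychalcone (oxa-Michael addition of the only free ortho hydroxyl, alpha-iodination, loss of HI, reoxidation of HI by DMSO) closes ring C of unit 1, and the acid methanolysis completes the loss of the peri MOM group that HI may already begin to remove.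

**Step 5**
Reactants: 8 5-methoxyresorcinol
Product: 9 1-methoxy-3,5-bis(methoxymethoxy)benzene
Conditions: NaH (2.5 equiv), MOMCl (2.4 equiv), DMF, 0 °C to rt
Reagents that add atoms: chloromethyl methyl ether (MOMCl), COCCl
Why: Double Williamson-type O-alkylation of the two unhindered phenoxides with the highly reactive alpha-chloro ether.

**Step 6**
Reactants: 9 1-methoxy-3,5-bis(methoxymethoxy)benzene
Product: 11 2-[4-methoxy-2,6-bis(methoxymethoxy)phenyl]-4,4,5,5-tetramethyl-1,3,2-dioxaborolane, via aryllithium 10 (not isolated)
Conditions: n-BuLi (1.15 equiv), THF, 0 °C; iPrOBpin, −78 °C to rt; aq. NH4Cl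
Reagents that add atoms: 2-isopropoxy-4,4,5,5-tetramethyl-1,3,2-dioxaborolane (iPrOBpin), CC(C)OB1OC(C)(C)C(C)(C)O1; n-butyllithium, [Li]CCCC (supplies the lithium of 10 only)
Why: Directed ortho-metalation removes the C–H flanked by the two lithium-chelating OMOM groups in preference to the two C–H bonds that have one OMOM and the weaker OMe director as neighbours, the aryllithium is trapped at boron with loss of isopropoxide, and any unsymmetrical isomer would be removed by chromatography.

**Step 7**
Reactants: 7 4'-benzyloxy-5-hydroxy-3'-iodo-7-methoxyflavone; 11 2-[4-methoxy-2,6-bis(methoxymethoxy)phenyl]-4,4,5,5-tetramethyl-1,3,2-dioxaborolane (1.5 equiv)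
Product: 12 4'-benzyloxy-5-hydroxy-7-methoxy-3'-[4-methoxy-2,6-bis(methoxymethoxy)phenyl]flavone
Conditions: Pd(OAc)2 (5 mol %), SPhos (10 mol %), K3PO4, degassed 1,4-dioxane/H2O, 90 °C
Reagents that add atoms: none
Why: Suzuki–Miyaura coupling in which the aryl iodide adds readily to zerovalent palladium and the bulky electron-rich phosphine SPhos is the established ligand for tri-ortho-substituted biaryls from 2,6-dialkoxyaryl boron reagents, while the chelated 5-OH is merely deprotonated and the MOM, benzyl and pyranone groups tolerate aqueous K3PO4.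

**Step 8**
Reactants: 12 4'-benzyloxy-5-hydroxy-7-methoxy-3'-[4-methoxy-2,6-bis(methoxymethoxy)phenyl]flavone
Product: 13 4'-benzyloxy-3'-(2,6-dihydroxy-4-methoxyphenyl)-5-hydroxy-7-methoxyflavone
Conditions: 3 M HCl, MeOH/THF, 55 °C
Reagents that add atoms: none
Why: Acid-catalysed acetal methanolysis frees both phenols, the solvent traps the oxocarbenium ion as dimethoxymethane, and the benzyl and methyl aryl ethers are stable to dilute acid.

**Step 9**
Reactants: 13 4'-benzyloxy-3'-(2,6-dihydroxy-4-methoxyphenyl)-5-hydroxy-7-methoxyflavone; 14 ethyl 4-methoxybenzoylacetate (3–4 equiv, reagent and flux)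
Product: 17 4'-O-benzyl-5''-O-methylputraflavone, via 4-methoxybenzoylketene 15 (not isolated), via aryl 1,3-diketone 16 (not isolated)
Conditions: neat melt in excess 14, 240–250 °C, argon sweep to carry off EtOH and H2O (a minimum of Ph2O only if the melt stays heterogeneous)
Reagents that add atoms: none
Why: Above about 200 °C 14 loses ethanol to give the aroylketene 15, which C-acylates the phloroglucinol-type ring of 13 at one of its two open carbons (between a free OH and the OMe) and so makes C4–C4a of unit 2 in the 2-hydroxyaryl 1,3-diketone 16. The only hydroxyl next to the new acyl group, the one that also neighbours the aryl-bearing carbon, then attacks the anisoyl carbonyl in a 6-exo-trig closure (ring O1–C2–C3–C4–C4a–C8a), and loss of water makes O1–C2 and the C2=C3 double bond, which closes ring C. The closest known reaction type is the Mentzer pyrone synthesis, the catalyst-free thermal condensation of phloroglucinol-type phenols with aroylacetic esters to 5,7-dioxygenated flavones. The step needs the 8-aryl and not the 6-aryl flavone: the two open carbons are exchanged by the local two-fold axis through C2 (aryl) and C5 (OMe) of the resorcinol ring and the third oxygen is blocked as its methyl ether, so every productive acylation leads to the same 8-aryl-7-hydroxy-5-methoxy pattern. It also needs chromone and not coumarin, and reaction on this ring only: without acid the ketone carbonyl is not activated for Pechmann-type attack, O-acylation of phenols by 15 is reversible at this temperature, and ring A of unit 1 as well as the freshly annulated ring are deactivated by their pyranone carbonyls. No stereocentre is formed, and the benzyl and methyl aryl ethers should be thermally inert at 240 °C.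

**Step 10**
Reactants: 17 4'-O-benzyl-5''-O-methylputraflavone
Product: 18 putraflavone
Conditions: BCl3 (1 M in CH2Cl2, 8 equiv), pentamethylbenzene (5 equiv), CH2Cl2, −78 °C to rt; MeOH, then dilute aq. HCl
Reagents that add atoms: none
Why: BCl3 binds the C4 carbonyl of unit 2 together with the peri 5-OMe oxygen so that chloride removes only this methyl group (chelation-assisted ether cleavage), the benzyl ether ionises already in the cold with capture of its cation by pentamethylbenzene (Friedel–Crafts scavenging), and the unchelated 7-OMe of unit 1 and 4'-OMe of unit 2 are not cleaved by BCl3 at or below room temperature.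

**Compound list**
1 | 4-hydroxy-3-iodobenzaldehyde | O=Cc1ccc(O)c(I)c1 | starting material
2 | 4-(benzyloxy)-3-iodobenzaldehyde | O=Cc1ccc(OCc2ccccc2)c(I)c1 | intermediate
3 | 2',6'-dihydroxy-4'-methoxyacetophenone | CC(=O)c1c(O)cc(OC)cc1O | starting material
4 | 2'-hydroxy-4'-methoxy-6'-(methoxymethoxy)acetophenone | CC(=O)c1c(O)cc(OC)cc1OCOC | intermediate
5 | (E)-4-benzyloxy-2'-hydroxy-3-iodo-4'-methoxy-6'-(methoxymethoxy)chalcone | COCOc1cc(OC)cc(O)c1C(=O)/C=C/c1ccc(OCc2ccccc2)c(I)c1 | intermediate
6 | 4'-benzyloxy-3'-iodo-7-methoxy-5-(methoxymethoxy)flavone (not isolated) | COCOc1cc(OC)cc2oc(-c3ccc(OCc4ccccc4)c(I)c3)cc(=O)c12 | intermediate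
7 | 4'-benzyloxy-5-hydroxy-3'-iodo-7-methoxyflavone | COc1cc(O)c2c(=O)cc(-c3ccc(OCc4ccccc4)c(I)c3)oc2c1 | intermediate
8 | 5-methoxyresorcinol | COc1cc(O)cc(O)c1 | starting material
9 | 1-methoxy-3,5-bis(methoxymethoxy)benzene | COCOc1cc(OC)cc(OCOC)c1 | intermediate
10 | [4-methoxy-2,6-bis(methoxymethoxy)phenyl]lithium (not isolated) | [Li]c1c(OCOC)cc(OC)cc1OCOC | intermediate
11 | 2-[4-methoxy-2,6-bis(methoxymethoxy)phenyl]-4,4,5,5-tetramethyl-1,3,2-dioxaborolane | COCOc1cc(OC)cc(OCOC)c1B1OC(C)(C)C(C)(C)O1 | intermediate
12 | 4'-benzyloxy-5-hydroxy-7-methoxy-3'-[4-methoxy-2,6-bis(methoxymethoxy)phenyl]flavone | COCOc1cc(OC)cc(OCOC)c1-c1cc(-c2cc(=O)c3c(O)cc(OC)cc3o2)ccc1OCc1ccccc1 | intermediate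
13 | 4'-benzyloxy-3'-(2,6-dihydroxy-4-methoxyphenyl)-5-hydroxy-7-methoxyflavone (key-step precursor) | COc1cc(O)c(-c2cc(-c3cc(=O)c4c(O)cc(OC)cc4o3)ccc2OCc2ccccc2)c(O)c1 | intermediate
14 | ethyl 4-methoxybenzoylacetate (ethyl 3-(4-methoxyphenyl)-3-oxopropanoate) | CCOC(=O)CC(=O)c1ccc(OC)cc1 | starting material
15 | 4-methoxybenzoylketene (3-(4-methoxyphenyl)-3-oxoprop-1-en-1-one, not isolated) | COc1ccc(cc1)C(=O)C=C=O | intermediate
16 | 1-{3-[2-benzyloxy-5-(5-hydroxy-7-methoxy-4-oxo-4H-chromen-2-yl)phenyl]-2,4-dihydroxy-6-methoxyphenyl}-3-(4-methoxyphenyl)propane-1,3-dione (not isolated) | COc1ccc(cc1)C(=O)CC(=O)c1c(OC)cc(O)c(-c2cc(-c3cc(=O)c4c(O)cc(OC)cc4o3)ccc2OCc2ccccc2)c1O | intermediate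
17 | 4'-O-benzyl-5''-O-methylputraflavone (unit 2: 5-OMe, 7-OH, 8-aryl, 4'-OMe; unit 1: 5-OH, 7-OMe, 4'-OBn; key-step product) | COc1ccc(-c2cc(=O)c3c(OC)cc(O)c(-c4cc(-c5cc(=O)c6c(O)cc(OC)cc6o5)ccc4OCc4ccccc4)c3o2)cc1 | intermediate
18 | putraflavone (7,4'''-di-O-methylamentoflavone) | COc1ccc(-c2cc(=O)c3c(O)cc(O)c(-c4cc(-c5cc(=O)c6c(O)cc(OC)cc6o5)ccc4O)c3o2)cc1 | target

**Total step count:** 10
**Longest linear sequence:** 7 steps (3 → 4 → 5 → 7 → 12 → 13 → 17 → 18; the branch from 1 is equally long)

**Steps most likely to fail**

1. **Step 9 (key step).**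
   - What may go wrong: the high-melting phenol may not dissolve in the melt. The aroylketene may be used up by self-condensation of the ketoester faster than it C-acylates the hindered ring. Slow benzyl migration may set in on long heating.
   - Fallback: the same two bonds are built stepwise with known chemistry, setting out from 13.
   - A Houben–Hoesch reaction (MeCN, ZnCl2, dry HCl, Et2O/dioxane, 0 °C) at the same symmetry-equivalent carbon should give the aryl methyl ketimine F1.
   - Hydrolysis in hot water gives the 3-aryl-2,4-dihydroxy-6-methoxyacetophenone F2.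
   - The polylithio derivative of F2 (LiHMDS in excess, THF, −78 °C) is C-acylated with 4-methoxybenzoyl chloride.
   - This comes back to the route at diketone 16, now isolated, which is cyclodehydrated (cat. H2SO4, AcOH, 90 °C) to 17.

2. **Step 7.**
   - What may go wrong: protodeboronation of the electron-rich, doubly ortho-alkoxylated boronate in the basic aqueous medium may outrun its slow transmetalation to the hindered arylpalladium iodide.
   - Fallback: the polarity of the partners is reversed so that the fragile ring carries the halide. It sets out from 7 and from aryllithium 10.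
   - Miyaura borylation of 7 (B2pin2, PdCl2(dppf), KOAc, dioxane, 90 °C) should give the flavone 3'-pinacolboronate F3. Its boron sits on an electron-poorer ring that has a single ortho substituent.
   - Quenching 10 with I2 (THF, −78 °C) gives 2-iodo-5-methoxy-1,3-bis(methoxymethoxy)benzene F4.
   - Coupling of F3 with F4 (Pd(OAc)2, SPhos, K3PO4, toluene/H2O, 100 °C) comes back to the route at 12.

3. **Step 10.**
   - What may go wrong: precipitation of boron chelates may stall the peri demethylation. Forcing the reaction may start to cleave the unchelated methyl ethers. Incomplete scavenging may lead to ring benzylation.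
   - Fallback: the two cleavages are separated into orthogonal operations, setting out from 17.
   - Hydrogenolysis (H2, Pd/C, THF/MeOH, rt) removes only the benzyl group and should give 5''-O-methylputraflavone F5.
   - Chelation-controlled demethylation of F5 with AlCl3 in MeCN (70 °C, then dilute HCl), which is selective for a 5-methoxy group peri to the flavone carbonyl, comes back to the route at 18.

**Further compounds**
F1 | step 9 | 4'-benzyloxy-3'-[2,6-dihydroxy-3-(1-iminoethyl)-4-methoxyphenyl]-5-hydroxy-7-methoxyflavone (Hoesch ketimine) | CC(=N)c1c(OC)cc(O)c(-c2cc(-c3cc(=O)c4c(O)cc(OC)cc4o3)ccc2OCc2ccccc2)c1O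
F2 | step 9 | 3'-(3-acetyl-2,6-dihydroxy-4-methoxyphenyl)-4'-benzyloxy-5-hydroxy-7-methoxyflavone | CC(=O)c1c(OC)cc(O)c(-c2cc(-c3cc(=O)c4c(O)cc(OC)cc4o3)ccc2OCc2ccccc2)c1O
F3 | step 7 | 4'-benzyloxy-5-hydroxy-7-methoxy-3'-(4,4,5,5-tetramethyl-1,3,2-dioxaborolan-2-yl)flavone | COc1cc(O)c2c(=O)cc(-c3ccc(OCc4ccccc4)c(B4OC(C)(C)C(C)(C)O4)c3)oc2c1
F4 | step 7 | 2-iodo-5-methoxy-1,3-bis(methoxymethoxy)benzene | COCOc1cc(OC)cc(OCOC)c1I
F5 | step 10 | 5''-O-methylputraflavone | COc1ccc(-c2cc(=O)c3c(OC)cc(O)c(-c4cc(-c5cc(=O)c6c(O)cc(OC)cc6o5)ccc4O)c3o2)cc1
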